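Take 2.66. The beta run stands at 36.2% target at 1.33 min, and the delta run stands at 34.8% at 30.0 s. That ratio of times between two tops is the clock ratio for the step from 108 °C to 124 °C. It is a reading and carries the scatter. I assume the charge does not move it, since these two runs differ in charge as well.

| flask | substrate | temperature | remark | time |
|---|---|---|---|---|
| beta | 0.050 M | 108 °C | run made earlier |  |
| delta | 0.20 M | 124 °C | run made earlier |  |
| blue | 0.10 M | 130 °C |  | 3.0 min |
| amber | 0.10 M | 100 °C |  | 3.0 min |
| ochre | 0.10 M |  | at 100 °C until 1.5 min, from then on at 130 °C | 3.0 min |
| green | 0.10 M | 115 °C |  | 3.0 min |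

beta run (percent of the substrate charged)

| time / min | target / % |
|---|---|
| 0.500 | 12.5 |
| 1.33 | 36.2 |
| 2.50 | 35.4 |
| 4.00 | 25.8 |
| 6.00 | 24.2 |

delta run (percent of the substrate charged)

| time / s | target / % |
|---|---|
| 10.0 | 13.8 |
| 15.0 | 24.6 |
| 30.0 | 34.8 |
| 60.0 | 32.4 |
| 120 | 33.1 |

(readings scatter by 1 percentage point)

1. the best flask by amount of target, in percent of the substrate charged; "all alike" if 1.5 percentage points covers them all (blue / amber / ochre / green / all alike)
2. amount of target at the end, in percent of the substrate charged, blue
3. amount of target at the end, in percent of the substrate charged, amber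
4. amount of target at the end, in percent of the substrate charged, ochre
5. amount of target at the end, in percent of the substrate charged, green

- the numbers in the tables scatter with a standard deviation of 1 percentage point

Scale any flask to beta's clock: multiply its time by the clock ratio, raised to its temperature step from 108 °C over the step between the runs. This is a thermal dose, the integral of a single rate. A single rate pacing the run is my assumption, and stretches of a run add only as far as that assumption holds.

Now keep the ledger of the substrate charged. At beta's top, target holds 36.2%, so 63.8% sits in forms you cannot read. By 6.00 min target has dropped to 24.2%, and 75.8% is unread. Delta's last reading stands at 5.32 min on the clock, near beta's last, yet target holds 33.1%, more than beta's. So I read the position from the clock and the plateau height from the temperature.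

Amber comes to 1.84 min, between beta's two top readings, so I book about 36.2%: kinetic control. Green comes to 4.60 min, later than beta's reading at 4.00 min. Between the two plateaus I book 28.1%. Ochre comes to 6.68 min and blue to 11.5 min, both further on. I book both near delta's 33.1%: thermodynamic control. So my best flask is amber.

The forecast differs. It names blue at 36%, with ochre 36%, amber 33% and green 29%, saying “Blue and ochre effectively tie, with amber close behind”.

    substrate → intermediate A (k = 0.0280 s⁻¹, Ea = 89.0 kJ mol⁻¹)
    intermediate A → intermediate B (k = 0.0590 s⁻¹, Ea = 96.0 kJ mol⁻¹)
    intermediate B ⇌ target (K = 10.0, k = 0.0100 s⁻¹, Ea = 93.0 kJ mol⁻¹, ΔH = −80.0 kJ mol⁻¹)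
    target ⇌ isomer of the product (K = 4.50, k = 0.00750 s⁻¹, Ea = 102 kJ mol⁻¹, ΔH = −49.0 kJ mol⁻¹)
    (constants at 100 °C)

Amber gives 39.8%, so amber is the best flask; blue gives 32.6%, ochre 32.6% and green 28.1%. Amber's 1.84 min on the clock put it among beta's top readings, and left until 30.0 min its target falls to 17.9%. The green flask read at 50 s stands at 1.28 min on the clock, beside beta's 1.33 min, and it holds 36.1% target.

The runs come from a simulation on assumed constants; the scatter is artificial.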